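## Retrosynthetic overview

1. C3–C1′ is cut first: coupling of a 3‑(methylsulfanyl)isochromenone core with the side‑chain (E)‑vinylstannane, which comes from L‑isoleucine (C4′ inverted, C3′ by chelation‑controlled addition).
2. Carbocycle (second ring): C4a–C5 by electroreductive Reformatsky‑type closure of a dichloromethyl ketone onto the pyranone carbonyl; the chlorine is carried in.
3. C5–C6: dichloromethyllithium opens the lactic‑acid dioxolanone and frees the C7 hydroxyl.
4. C8–C8a: anti aldol of 6‑(methylsulfanyl)dihydropyranone (pyran ring, formed first from an α‑oxo ketene dithioacetal and CH2O) with a lactic‑acid‑derived quaternary aldehyde.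
5. Stereocentres: C7, C4′ and C5′ are bought ((S)‑lactic acid, L‑isoleucine); C8, C8a and C3′ are relayed from them.

Assumption: atom labels C1–C8a and C1′–C7′ follow the isochromene numbering of the target; 4,4‑bis(methylsulfanyl)but‑3‑en‑2‑one and (E)‑1,2‑bis(tributylstannyl)ethene are bought.

## Route

Step 1
Reactants: 1 (S)-lactic acid
Product: 2 (2S,5S)-2-tert-butyl-5-methyl-1,3-dioxolan-4-one
Conditions: t-BuCHO, TsOH·H2O (cat.), H2SO4 (cat.), pentane, reflux (Dean–Stark); recrystallisation Et2O/pentane, −78 °C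
Reagents that add atoms: pivaldehyde, CC(C)(C)C=O
Why: Acid‑catalysed acetalisation (Seebach dioxolanone formation) under thermodynamic control gives mainly the cis acetal, purified by cold crystallisation, so the lactic acid stereocentre is copied onto the acetal carbon (2S).

Step 2
Reactants: 2 (2S,5S)-2-tert-butyl-5-methyl-1,3-dioxolan-4-one
Product: 4 (2S,5R)-2-tert-butyl-5-(hydroxymethyl)-5-methyl-1,3-dioxolan-4-one, via lithium enolate 3 (not isolated)
Conditions: LiN(iPr)2, THF, −78 °C; CH2O (g), −78 °C; AcOH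
Reagents that add atoms: formaldehyde, C=O
Why: Seebach self‑regeneration of stereocentres, in which the planar enolate undergoes aldol addition to formaldehyde on the face opposite the tert‑butyl group, rebuilding C7 as a quaternary centre with net retention.

Step 3
Reactants: 4 (2S,5R)-2-tert-butyl-5-(hydroxymethyl)-5-methyl-1,3-dioxolan-4-one
Product: 5 (2S,4R)-2-tert-butyl-4-methyl-5-oxo-1,3-dioxolane-4-carbaldehyde
Conditions: Dess–Martin periodinane, CH2Cl2, 0 °C → rt; used crude
Reagents that add atoms: none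
Why: Dess–Martin oxidation of the neopentyl primary alcohol gives the non‑enolisable aldehyde under neutral conditions that leave the acetal and the quaternary centre untouched.

Step 4
Reactants: 6 4,4-bis(methylsulfanyl)but-3-en-2-one
Product: 9 6-(methylsulfanyl)-2,3-dihydro-4H-pyran-4-one, via lithium enolate 7 (not isolated), via hydroxy ketone 8 (not isolated)
Conditions: LiN(iPr)2, THF, −78 °C; CH2O (g); AcOH; crude, then TsOH·H2O (10 mol%), CH2Cl2, rt
Reagents that add atoms: formaldehyde, C=O
Why: Kinetic aldol addition of the methyl‑ketone enolate to formaldehyde, then acid‑catalysed 6‑endo oxa‑Michael addition–elimination (loss of MeSH) on the α‑oxo ketene dithioacetal, closes the pyran ring without creating a stereocentre.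

Step 5
Reactants: 9 6-(methylsulfanyl)-2,3-dihydro-4H-pyran-4-one; 5 (2S,4R)-2-tert-butyl-4-methyl-5-oxo-1,3-dioxolane-4-carbaldehyde
Product: 12 (2S,5R)-2-tert-butyl-5-{(R)-hydroxy[(3S)-6-(methylsulfanyl)-4-oxo-3,4-dihydro-2H-pyran-3-yl]methyl}-5-methyl-1,3-dioxolan-4-one, via lithium enolate 10 (not isolated), via bromomagnesium enolate 11 (not isolated)
Conditions: LiN(iPr)2, THF, −78 °C; MgBr2·OEt2; then 5, −78 °C; AcOH, −78 °C
Reagents that add atoms: none
Why: Aldol addition through a closed Zimmerman–Traxler chair, in which the ring‑constrained E enolate gives the anti C8/C8a relationship (8aS) and magnesium bridging the aldehyde and lactone carbonyls of 5 holds C7 so that the enolate adds anti to the ring C–O bond and past the methyl group (polar Felkin–Anh), giving 8R.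

Step 6
Reactants: 12 (2S,5R)-2-tert-butyl-5-{(R)-hydroxy[(3S)-6-(methylsulfanyl)-4-oxo-3,4-dihydro-2H-pyran-3-yl]methyl}-5-methyl-1,3-dioxolan-4-one
Product: 13 (3S)-3-[(1R,2R)-4,4-dichloro-1,2-dihydroxy-2-methyl-3-oxobutyl]-6-(methylsulfanyl)-2,3-dihydro-4H-pyran-4-one
Conditions: CH2Cl2, n-BuLi, THF, −100 °C (LiCHCl2, 3.5 equiv); then 12, −100 → −78 °C; AcOH, −78 °C
Reagents that add atoms: dichloromethyllithium, [Li]C(Cl)Cl (made in the flask from dichloromethane, ClCCl)
Why: Nucleophilic acyl substitution of the activated lactone by dichloromethyllithium stops at the ketone (held as its enolate), the released hemiacetal alkoxide collapses to pivaldehyde and the free C7 alcohol, and the less electrophilic vinylogous‑thioester ketone and all stereocentres are left alone.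

Step 7
Reactants: 13 (3S)-3-[(1R,2R)-4,4-dichloro-1,2-dihydroxy-2-methyl-3-oxobutyl]-6-(methylsulfanyl)-2,3-dihydro-4H-pyran-4-one
Product: 16 (7R,8R,8aS)-5-chloro-7,8-dihydroxy-7-methyl-3-(methylsulfanyl)-7,8-dihydro-1H-isochromen-6(8aH)-one, via chlorozinc enolate 14 (not isolated), via chlorohydrin 15 (not isolated)
Conditions: undivided cell, Zn anode, glassy‑carbon cathode, Et4NBF4 (0.1 M), DMF, −20 °C, constant potential (−1.2 V vs Ag/AgCl), 2.1 F mol−1; then 1 M HCl, THF, 0 °C → rt
Reagents that add atoms: none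
Why: Proposed new method: cathodic two‑electron cleavage of one C–Cl bond of the α,α‑dichloromethyl ketone (expected near −1.1 V, well positive of the vinylogous thioester and of the remaining α‑C–Cl bond) gives an α‑chloro enolate that is captured by Zn2+ from the sacrificial anode, this electrogenerated Reformatsky‑type reagent closes the six‑membered ring on the C4a carbonyl (6‑enolendo‑exo‑trig) without added base so that C8a is not enolised and the β‑hydroxy ketone is not cleaved, and acid work‑up dehydrates the donor‑stabilised tertiary carbinol to the 5‑chloro dienone with the chlorine already in place; the closest known reaction types are the sacrificial‑anode electrochemical Reformatsky reaction of α‑halo esters and the SmI2‑ or CrCl2‑mediated condensation of α,α‑dihalo carbonyl compounds with aldehydes, none shown for a dichloromethyl ketone, a vinylogous ester acceptor or a ring closure.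

Step 8
Reactants: 16 (7R,8R,8aS)-5-chloro-7,8-dihydroxy-7-methyl-3-(methylsulfanyl)-7,8-dihydro-1H-isochromen-6(8aH)-one
Product: 17 (7R,8R,8aS)-5-chloro-7-hydroxy-7-methyl-3-(methylsulfanyl)-6-oxo-6,7,8,8a-tetrahydro-1H-isochromen-8-yl acetate
Conditions: Ac2O, pyridine, DMAP (cat.), CH2Cl2, 0 °C
Reagents that add atoms: acetic anhydride, CC(=O)OC(C)=O
Why: DMAP‑catalysed acylation takes the secondary C8 alcohol only, because the tertiary C7 alcohol is too hindered at 0 °C and pyridine is too weak a base to enolise C8a.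

Step 9
Reactants: 18 L-isoleucine
Product: 19 (2S,3S)-2-hydroxy-3-methylpentanoic acid
Conditions: NaNO2, 1 M H2SO4, H2O, 0 °C → rt
Reagents that add atoms: water, O
Why: Diazotisation of the α‑amino acid (hydroxy‑de‑amination) goes with retention by double inversion through the α‑lactone, so both bought stereocentres are kept.

Step 10
Reactants: 19 (2S,3S)-2-hydroxy-3-methylpentanoic acid
Product: 20 (3S,4S)-3-hydroxy-4-methylhexan-2-one
Conditions: MeLi (3.5 equiv), THF, 0 °C → rt; inverse quench into cold 1 M HCl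
Reagents that add atoms: methyllithium, [Li]C
Why: Addition of methyllithium to the lithium carboxylate gives a geminal dialkoxide that is stable to further addition and releases the methyl ketone only on acidic quench, so no enolisable ketone is present under basic conditions.

Step 11
Reactants: 20 (3S,4S)-3-hydroxy-4-methylhexan-2-one
Product: 23 (3R,4S)-3-hydroxy-4-methylhexan-2-one, via triflate 21 (not isolated), via nitrite ester 22 (not isolated)
Conditions: Tf2O, pyridine, CH2Cl2, −40 °C; Bu4N+NO2−, DMF, 0 °C → rt; H2O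
Reagents that add atoms: tetrabutylammonium nitrite, CCCC[N+](CCCC)(CCCC)CCCC.[O-]N=O
Why: Lattrell–Dax inversion, in which SN2 displacement of the α‑keto triflate by nitrite oxygen and hydrolysis of the nitrite ester inverts C3 to R and so gives the 4′R,5′S relationship of the target.

Step 12
Reactants: 23 (3R,4S)-3-hydroxy-4-methylhexan-2-one
Product: 25 (1E,3R,4R,5S)-3,5-dimethyl-1-(tributylstannyl)hept-1-ene-3,4-diol, via bromomagnesium alkoxide 24 (not isolated)
Conditions: (E)-Bu3SnCH=CHSnBu3 (2.4 equiv), n-BuLi (2.3 equiv), THF, −78 °C; MgBr2·OEt2; then 23, −78 → −20 °C; aq. NH4Cl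
Reagents that add atoms: (E)-1,2-bis(tributylstannyl)ethene, CCCC[Sn](CCCC)(CCCC)/C=C/[Sn](CCCC)(CCCC)CCCC
Why: Cram‑chelate controlled 1,2‑addition, in which the magnesium alkoxide chelates the ketone and the vinyl Grignard reagent adds from the face opposite the sec‑butyl group to give the 3R tertiary alcohol with the E vinylstannane intact.

Step 13
Reactants: 17 (7R,8R,8aS)-5-chloro-7-hydroxy-7-methyl-3-(methylsulfanyl)-6-oxo-6,7,8,8a-tetrahydro-1H-isochromen-8-yl acetate; 25 (1E,3R,4R,5S)-3,5-dimethyl-1-(tributylstannyl)hept-1-ene-3,4-diol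
Product: 26 8a-epi-hypocrellone A
Conditions: Pd(PPh3)4 (5 mol%), Cu(O2CC4H3S) (copper thiophene-2-carboxylate, 1.5 equiv), THF, 50 °C
Reagents that add atoms: none
Why: Liebeskind–Srogl‑type C–S cross‑coupling with an organostannane, in which the copper carboxylate activates the vinylogous thioester C–SMe bond for oxidative addition to zerovalent palladium and takes up the thiolate, and the vinyl group is transferred with retention of E geometry under neutral conditions that spare the acetate, the free hydroxyls and the C5 chloride.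

## Compound list

1 | (S)-lactic acid | C[C@H](O)C(=O)O | starting material
2 | (2S,5S)-2-tert-butyl-5-methyl-1,3-dioxolan-4-one | C[C@@H]1O[C@H](C(C)(C)C)OC1=O | intermediate
3 | lithium enolate of 2 (lithium (2S)-2-tert-butyl-5-methyl-1,3-dioxol-4-olate) | [Li+].CC1=C([O-])O[C@@H](C(C)(C)C)O1 | intermediate
4 | (2S,5R)-2-tert-butyl-5-(hydroxymethyl)-5-methyl-1,3-dioxolan-4-one | C[C@]1(CO)O[C@H](C(C)(C)C)OC1=O | intermediate
5 | (2S,4R)-2-tert-butyl-4-methyl-5-oxo-1,3-dioxolane-4-carbaldehyde | C[C@]1(C=O)O[C@H](C(C)(C)C)OC1=O | intermediate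
6 | 4,4-bis(methylsulfanyl)but-3-en-2-one | CC(=O)C=C(SC)SC | starting material
7 | lithium enolate of 6 | [Li+].C=C([O-])C=C(SC)SC | intermediate
8 | 5-hydroxy-1,1-bis(methylsulfanyl)pent-1-en-3-one | OCCC(=O)C=C(SC)SC | intermediate
9 | 6-(methylsulfanyl)-2,3-dihydro-4H-pyran-4-one | CSC1=CC(=O)CCO1 | intermediate
10 | lithium enolate of 9 | [Li+].CSC1=CC([O-])=CCO1 | intermediate
11 | bromomagnesium enolate of 9 | CSC1=CC(O[Mg]Br)=CCO1 | intermediate
12 | (2S,5R)-2-tert-butyl-5-{(R)-hydroxy[(3S)-6-(methylsulfanyl)-4-oxo-3,4-dihydro-2H-pyran-3-yl]methyl}-5-methyl-1,3-dioxolan-4-one | CSC1=CC(=O)[C@H]([C@@H](O)[C@@]2(C)O[C@H](C(C)(C)C)OC2=O)CO1 | intermediate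
13 | (3S)-3-[(1R,2R)-4,4-dichloro-1,2-dihydroxy-2-methyl-3-oxobutyl]-6-(methylsulfanyl)-2,3-dihydro-4H-pyran-4-one | CSC1=CC(=O)[C@H]([C@@H](O)[C@@](C)(O)C(=O)C(Cl)Cl)CO1 | intermediate
14 | chlorozinc enolate of 13 (O‑bound ClZn, divalent zinc) | CSC1=CC(=O)[C@H]([C@@H](O)[C@@](C)(O)C(O[Zn]Cl)=CCl)CO1 | intermediate
15 | (7R,8R,8aS)-5-chloro-4a,7,8-trihydroxy-7-methyl-3-(methylsulfanyl)-4a,5,8,8a-tetrahydro-1H-isochromen-6(7H)-one, mixture at C4a and C5 | CSC1=CC2(O)C(Cl)C(=O)[C@](C)(O)[C@H](O)[C@@H]2CO1 | intermediate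
16 | (7R,8R,8aS)-5-chloro-7,8-dihydroxy-7-methyl-3-(methylsulfanyl)-7,8-dihydro-1H-isochromen-6(8aH)-one | CSC1=CC2=C(Cl)C(=O)[C@](C)(O)[C@H](O)[C@@H]2CO1 | intermediate
17 | (7R,8R,8aS)-5-chloro-7-hydroxy-7-methyl-3-(methylsulfanyl)-6-oxo-6,7,8,8a-tetrahydro-1H-isochromen-8-yl acetate | CSC1=CC2=C(Cl)C(=O)[C@](C)(O)[C@H](OC(C)=O)[C@@H]2CO1 | intermediate
18 | L-isoleucine | CC[C@H](C)[C@H](N)C(=O)O | starting material
19 | (2S,3S)-2-hydroxy-3-methylpentanoic acid | CC[C@H](C)[C@H](O)C(=O)O | intermediate
20 | (3S,4S)-3-hydroxy-4-methylhexan-2-one | CC[C@H](C)[C@H](O)C(C)=O | intermediate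
21 | (3S,4S)-4-methyl-2-oxohexan-3-yl trifluoromethanesulfonate | CC[C@H](C)[C@H](OS(=O)(=O)C(F)(F)F)C(C)=O | intermediate
22 | (3R,4S)-4-methyl-2-oxohexan-3-yl nitrite | CC[C@H](C)[C@@H](ON=O)C(C)=O | intermediate
23 | (3R,4S)-3-hydroxy-4-methylhexan-2-one | CC[C@H](C)[C@@H](O)C(C)=O | intermediate
24 | bromomagnesium alkoxide of 23 | CC[C@H](C)[C@@H](O[Mg]Br)C(C)=O | intermediate
25 | (1E,3R,4R,5S)-3,5-dimethyl-1-(tributylstannyl)hept-1-ene-3,4-diol | CC[C@H](C)[C@@H](O)[C@](C)(O)/C=C/[Sn](CCCC)(CCCC)CCCC | intermediate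
26 | 8a-epi-hypocrellone A, (7R,8R,8aS)-5-chloro-3-[(1E,3R,4R,5S)-3,4-dihydroxy-3,5-dimethylhept-1-en-1-yl]-7-hydroxy-7-methyl-6-oxo-6,7,8,8a-tetrahydro-1H-isochromen-8-yl acetate | CC[C@H](C)[C@@H](O)[C@](C)(O)/C=C/C1=CC2=C(Cl)C(=O)[C@](C)(O)[C@H](OC(C)=O)[C@@H]2CO1 | target

## Step count and risks

Total steps: 13. Longest linear sequence: 8 (steps 1, 2, 3, 5, 6, 7, 8, 13).

Steps most likely to fail:

**Step 5 (aldol).** The anti C8/C8a relationship is secure, but the facial selectivity at C8 of this α‑quaternary aldehyde rests on a chelate model. An α‑chelate through the ring oxygen, or a non‑chelated pathway passing the lactone carbon, would give the C8,C8a‑bis‑epimer; retro‑aldol or dehydration of 12 is also possible. The fallback sets out from 9 and 2 and returns at 12. It reverses the polarity of the union so that C7–C8 is made by the dioxolanone enolate. Compound 9 is formylated (HCO2Et, NaH) to the hydroxymethylene ketone F1 and dehydrogenated (DDQ) to the pyrone aldehyde F2. The lithium enolate 3 adds to F2 through the Zimmerman–Traxler chair (methyl cis to O–Li, aldehyde residue equatorial), giving the 7,8‑erythro adduct, which is trapped in the flask with Et3SiCl as the silyl ether F3. LiBH(s-Bu)3 delivers hydride to C1 of the pyrone, and the enolate is protonated at −78 °C on the face opposite the quaternary centre (allylic strain keeps H8 in the enolate plane) to give the silyl ether F4. HF·pyridine then returns 12.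

**Step 7 (the new electrochemical ring closure).** The hydroxyls of 13 may protonate the electrogenerated enolate, giving the chloromethyl ketone. The second C–Cl bond or the C–S bond may be reduced. The zinc alkoxide may close to a Darzens epoxide instead of dehydrating. The fallback uses known chemistry, sets out from 12 and returns at 16. Chloromethyllithium (ICH2Cl, MeLi·LiBr, THF, −78 °C) opens the dioxolanone to the chloromethyl ketone F5 with loss of pivaldehyde. Acid‑catalysed intramolecular aldol condensation (TsOH, benzene, 50 °C) of its only possible enol with the pyranone carbonyl then gives 16 without any reduction step.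

**Step 13 (C–S coupling).** The doubly vinylogous thioester is hindered and electron‑rich, and the copper salt may bind the diol of 25 or promote protodestannylation. The fallback sets out from 17 and returns at 26. Sulfuryl chloride (CH2Cl2, −78 °C) exchanges the methylsulfanyl group for chloride to give the 3‑chloro compound F6, a doubly vinylogous acid chloride. F6 then undergoes a conventional Stille coupling with 25 (Pd(PPh3)4, CuI, LiCl, THF, 40 °C).

## Further compounds

F1 | step 5 | 3-(hydroxymethylidene)-6-(methylsulfanyl)-2,3-dihydro-4H-pyran-4-one | CSC1=CC(=O)C(=CO)CO1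
F2 | step 5 | 6-(methylsulfanyl)-4-oxo-4H-pyran-3-carbaldehyde | CSC1=CC(=O)C(C=O)=CO1
F3 | step 5 | (2S,5R)-2-tert-butyl-5-methyl-5-{(R)-[6-(methylsulfanyl)-4-oxo-4H-pyran-3-yl][(triethylsilyl)oxy]methyl}-1,3-dioxolan-4-one | CSC1=CC(=O)C(=CO1)[C@@H](O[Si](CC)(CC)CC)[C@@]2(C)O[C@H](C(C)(C)C)OC2=O
F4 | step 5 | (2S,5R)-2-tert-butyl-5-methyl-5-{(R)-[(3S)-6-(methylsulfanyl)-4-oxo-3,4-dihydro-2H-pyran-3-yl][(triethylsilyl)oxy]methyl}-1,3-dioxolan-4-one | CSC1=CC(=O)[C@H]([C@@H](O[Si](CC)(CC)CC)[C@@]2(C)O[C@H](C(C)(C)C)OC2=O)CO1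
F5 | step 7 | (3S)-3-[(1R,2R)-4-chloro-1,2-dihydroxy-2-methyl-3-oxobutyl]-6-(methylsulfanyl)-2,3-dihydro-4H-pyran-4-one | CSC1=CC(=O)[C@H]([C@@H](O)[C@@](C)(O)C(=O)CCl)CO1
F6 | step 13 | (7R,8R,8aS)-3,5-dichloro-7-hydroxy-7-methyl-6-oxo-6,7,8,8a-tetrahydro-1H-isochromen-8-yl acetate | ClC1=CC2=C(Cl)C(=O)[C@](C)(O)[C@H](OC(C)=O)[C@@H]2CO1
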